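(The numbers in the tables are calculated for an exercise; scatter was added.)

**The question.** How much of the free monomer has reacted in the ash flask at 80 min, and how long are its chains on average?

1. average number of monomer units in a chain (chains begun, living or dead) at 80 min
2. part of the free monomer that has reacted at 80 min

| setting | ash | birch | flask |
|---|---|---|---|
| free monomer | 0.69 M | 0.69 M | 0.69 M |
| pre-initiator | 1 mol% | 0.67 mol% | 1 mol% |
| remark | the very flask that is asked about, followed so far | run made earlier |  |
| time |  |  | 80 min |

| run | time / min | monomer in chains / % | free monomer / % |
|---|---|---|---|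
| ash | 2.50 | 3 | 98 |
| ash | 5.00 | 3 | 100 |
| ash | 8.00 | 0 | 95 |
| ash | 10.0 | 0 | 96 |
| ash | 12.0 | 4 | 96 |
| ash | 15.0 | 0 | 95 |
| birch | 10.0 | 0 | 92 |
| birch | 20.0 | 0 | 89 |
| birch | 30.0 | 0 | 84 |
| birch | 40.0 | 0 | 84 |
| birch | 50.0 | 0 | 81 |
| birch | 60.0 | 0 | 76 |

(standard deviation of a reading: 2 percentage points)

**Reading the loss.** In the birch run the free monomer falls steadily, yet monomer in chains still reads 0% at 60.0 min, so the monomer is leaving for somewhere these readings do not show. We take the plainest case as our zero: a loss that ignores the pre-initiator, where each monomer molecule has the same chance per minute. From 76% left at 60.0 min we read 152 min, the loss half-life, the first-order time that halves whatever free monomer is left.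

**Testing it.** The ash run has 1 mol% pre-initiator against 0.67 mol% in birch. The half-life predicts 93.4% left at 15.0 min, and ash reads 95%, a gap of 1.6 percentage points against a scatter of 2 points. So we expect 30.6% reacted at 80 min. The runs do not count chains, so we commit to no average length.

**The forecast.** It gives 32% reacted and an average of 30 units, holding that “the monomer is going somewhere unmeasured”.

**The flask.** The ash flask gives 30.5% reacted and an average of 18.3 units, so the forecast's average is high by a factor of 1.64.

    free monomer + living end → monomer in chains + living end, rate k1*[living end]*[free monomer] (k = 0.0180 M⁻¹ s⁻¹)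
    free monomer + initiator → living end + monomer in chains (k = 0.00370 M⁻¹ s⁻¹)
    pre-initiator → initiator (k = 3.60 × 10⁻⁵ s⁻¹)
    monomer in chains + living end → free monomer + living end, rate k4*[living end] as long as [monomer in chains] is above zero (k = 0.00290 s⁻¹)
    free monomer → uncatalysed product (k = 7.30 × 10⁻⁵ s⁻¹)
    initiator → spent initiator (k = 0.00340 s⁻¹)

**Where it went.** Our loss half-life, a reading of 152 min from the birch run, gave 30.6% for the ash flask. There, at 80.0 min, the half-life of free monomer by its turning into uncatalysed product is 160 min, much shorter than the 1300 h by its reaction with initiator. The ash flask then holds 29.4% uncatalysed product and 1.08% monomer in chains.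

**A second flask.** The neighbour flask has the same charge as the ash flask, read at 3.0 h. That time is 1.18 loss half-lives, which gives 56.0% reacted; the computed result is 56.8%.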